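**Plan**

1. Locants (labdane numbering): ring A = C1–C5 and C10; ring B = C5–C10; C17 is the methyl on C8, C18 (CO2H) and C19 (CH3) sit on C4, C20 is the methyl on C10, and the side chain C11–C16 on C9 carries C13 and the C15 acetate.
2. Retrosynthesis: the benzyl ester is removed last. The tertiary carbinol C8(OH)(C17) beside C7H2 is read as a hydrated C7=C8 bond, so ring B becomes a cyclohexene. Ring A is cut at C3–C4 (enolate alkylation). Ring B is then cut at C5–C6 and C9–C10 into a C6–C9 diene and an acyclic C5=C10 alkene.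
3. Enabling feature: on ring B the groups C20 (on C10), C11 (on C9) and C4 (on C5) are all cis, C1 alone is on the other face, and C20 is anti to H5. This is the endo adduct of an (E,E)-diene with an (E)-trisubstituted alkene whose activating carbonyl is C4, so C4 enters as the ketone of an α-keto ester.
4. Forward: (S)-citronellol supplies C7–C9 and C11–C17. A phenylthio group on C6 steers the regiochemistry. Ring B arises by [4+2]; ring A by methylenation of C4=O and hydride-triggered C3–C4 closure. Sulfur is then removed, C7=C8 is hydrated and the benzyl group is cleaved.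
5. Stereochemistry: C13 comes from citronellol. C5, C9 and C10 come from the cycloaddition (alkene geometries, endo rule, chiral copper Lewis acid). C4 comes from allylic 1,3-strain in the ring closure. C8 comes from attack anti to the axial C20 methyl.

Key step: step 5

Assumption: the (R,R)-ligand in step 5 is taken to expose the enantioface of 8 that leads to 9; if the sense proves opposite, the (S,S)-ligand is used and nothing else changes.

**Route**

Step 1
Reactants: 1 (S)-citronellol
Product: 2 (S)-citronellyl acetate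
Conditions: Ac2O, pyridine, DMAP (cat.), CH2Cl2, 0 °C → rt
Reagents that add atoms: acetic anhydride, CC(=O)OC(C)=O
Why: Acylation of the primary alcohol installs the acetate of the target at the outset, where it also protects the oxygen, and leaves the stereocentre (C13 of the target) untouched.

Step 2
Reactants: 2 (S)-citronellyl acetate
Product: 3 (3S,6E)-3,7-dimethyl-8-oxooct-6-en-1-yl acetate
Conditions: SeO2, 1,4-dioxane, H2O (trace), 80 °C
Reagents that add atoms: selenium dioxide, O=[Se]=O
Why: Allylic oxidation with SeO2 (ene reaction, then [2,3]-shift) attacks the (E)-methyl group of the trisubstituted alkene and should give the (E)-enal, whose formyl carbon becomes C7 and whose remaining methyl becomes C17.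

Step 3
Reactants: 3 (3S,6E)-3,7-dimethyl-8-oxooct-6-en-1-yl acetate
Product: 4 (3S,6E,8E)-3,7-dimethyl-9-(phenylsulfanyl)nona-6,8-dien-1-yl acetate
Conditions: (EtO)2P(O)CH2SPh, n-BuLi, THF, −78 → 40 °C
Reagents that add atoms: diethyl [(phenylsulfanyl)methyl]phosphonate, CCOP(=O)(CSc1ccccc1)OCC
Why: Horner–Wadsworth–Emmons olefination with the sulfur-stabilised phosphonate anion, which adds to the aldehyde far faster than to the acetate, adds C6 as a mainly (E)-vinyl sulfide and gives the 1-phenylthio diene, the minor (8Z) isomer being removed by chromatography.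

Step 4
Reactants: 5 5-bromopent-1-yne; 6 benzyl chlorooxoacetate
Product: 8 benzyl (3E)-7-bromo-4-methyl-2-oxohept-3-enoate, via alkenylalane 7 (not isolated)
Conditions: Me3Al, Cp2ZrCl2 (cat.), CH2Cl2, rt; then 6, THF, −30 → 0 °C
Reagents that add atoms: trimethylaluminium, C[Al](C)C
Why: Zirconium-catalysed syn-carboalumination (Negishi) puts methyl on the internal and aluminium on the terminal alkyne carbon, and acylation of the alkenyl–aluminium bond with retention should give the (E)-keto ester in which the future C20 methyl is cis to the keto carbon C4 and the bromopropyl chain (C1–C3) is trans.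

Step 5
Reactants: 4 (3S,6E,8E)-3,7-dimethyl-9-(phenylsulfanyl)nona-6,8-dien-1-yl acetate; 8 benzyl (3E)-7-bromo-4-methyl-2-oxohept-3-enoate
Product: 9 benzyl 2-[(1S,2S,5R,6S)-5-[(3S)-5-(acetyloxy)-3-methylpentyl]-6-(3-bromopropyl)-4,6-dimethyl-2-(phenylsulfanyl)cyclohex-3-en-1-yl]-2-oxoacetate
Conditions: Cu(SbF6)2 with (R,R)-2,2'-(propane-2,2-diyl)bis(4-tert-butyl-4,5-dihydro-1,3-oxazole) (10 mol%), 4 Å molecular sieves, CH2Cl2, −40 → 0 °C
Reagents that add atoms: none
Why: Proposed new method: with both carbonyl oxygens of 8 bound to the divalent copper centre the C5=C10 bond is strongly LUMO-lowered, and a concerted but asynchronous [4+2] is expected in which C9 of 4 (the diene terminus remote from sulfur, with the largest HOMO coefficient) bonds first to the β-carbon C10 and the sulfur-bearing C6 then bonds to C5. The closest known reaction types are the bis(oxazoline)–copper-catalysed cycloadditions of γ-monosubstituted 2-oxobut-3-enoates and the Lewis acid Diels–Alder reactions of 1-arylthio dienes and of β,β-disubstituted enones; the new element is their combination on a γ,γ-disubstituted keto ester, which makes the quaternary C10. Ring B is closed by an intermolecular, suprafacial–suprafacial endo [4+2]. The (E)-geometry of 8 puts the C20 methyl cis to the keto ester on C5 (hence C20 anti to H5, the later trans ring fusion), the (6E,8E)-geometry of 4 together with the endo position of the chelated keto ester puts C11 on C9 and the sulfur on C6 cis to that keto ester, and the C2-symmetric ligand blocks one face of the chelate so that C5, C6, C9 and C10 arise in one absolute sense beside the untouched C13. The step needs regio-, endo-, enantioface and periselectivity (carbon [4+2] against the oxa-[4+2] of the O=C4–C5=C10 unit with the vinyl sulfide); these rest on the sulfur donor (which overrides the opposite bias of the 1-alkyl group), on secondary overlap of the diene with the chelated dicarbonyl, on the ligand, and on the fact that the oxa-[4+2] would have to join the internal carbon C7 to the hindered C10.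

Step 6
Reactants: 9 benzyl 2-[(1S,2S,5R,6S)-5-[(3S)-5-(acetyloxy)-3-methylpentyl]-6-(3-bromopropyl)-4,6-dimethyl-2-(phenylsulfanyl)cyclohex-3-en-1-yl]-2-oxoacetate
Product: 10 benzyl 2-[(1S,2S,5R,6S)-5-[(3S)-5-(acetyloxy)-3-methylpentyl]-6-(3-bromopropyl)-4,6-dimethyl-2-(phenylsulfanyl)cyclohex-3-en-1-yl]prop-2-enoate
Conditions: Zn, CH2Br2, TiCl4, THF, 0 °C → rt
Reagents that add atoms: dibromomethane, BrCBr
Why: Lombardo methylenation turns the ketone carbonyl C4=O into C4=CH2 (the future C19 methyl) under non-basic conditions, so that neither epimerisation at C5 nor β-elimination of thiophenol from the β-thio ketone should occur and both esters stay intact.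

Step 7
Reactants: 10 benzyl 2-[(1S,2S,5R,6S)-5-[(3S)-5-(acetyloxy)-3-methylpentyl]-6-(3-bromopropyl)-4,6-dimethyl-2-(phenylsulfanyl)cyclohex-3-en-1-yl]prop-2-enoate
Product: 12 benzyl (1S,4aS,5R,8S,8aS)-5-[(3S)-5-(acetyloxy)-3-methylpentyl]-1,4a,6-trimethyl-8-(phenylsulfanyl)-1,2,3,4,4a,5,8,8a-octahydronaphthalene-1-carboxylate, via lithium enolate 11 (not isolated)
Conditions: LiB(s-Bu)3H (1.05 equiv), THF, −78 °C; then DMPU, −78 → 0 °C
Reagents that add atoms: none
Why: Conjugate hydride addition to the 2-substituted acrylate (tandem 1,4-reduction–alkylation) makes the C4 ester enolate with its new C19 methyl, which closes ring A by 6-exo-tet SN2 at the C3 bromide; allylic 1,3-strain keeps the enolate carbon C18 eclipsed with H5 while C3 arrives from the C10 side, so the ester should end equatorial and the methyl axial, and the trans ring fusion follows from the C1/C4 anti relation made in step 5.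

Step 8
Reactants: 12 benzyl (1S,4aS,5R,8S,8aS)-5-[(3S)-5-(acetyloxy)-3-methylpentyl]-1,4a,6-trimethyl-8-(phenylsulfanyl)-1,2,3,4,4a,5,8,8a-octahydronaphthalene-1-carboxylate
Product: 13 benzyl (1S,4aS,5R,8aS)-5-[(3S)-5-(acetyloxy)-3-methylpentyl]-1,4a,6-trimethyl-1,2,3,4,4a,5,8,8a-octahydronaphthalene-1-carboxylate
Conditions: Raney Ni (W-2, deactivated in acetone), THF/EtOH, 0 °C → rt
Reagents that add atoms: none
Why: Hydrogenolysis of the axial, allylic C6–S bond on nickel removes the regiocontrol group and its syn-axial strain with C19 and C20, and the hindered trisubstituted C7=C8 bond should stay in place as the more stable allylic isomer.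

Step 9
Reactants: 13 benzyl (1S,4aS,5R,8aS)-5-[(3S)-5-(acetyloxy)-3-methylpentyl]-1,4a,6-trimethyl-1,2,3,4,4a,5,8,8a-octahydronaphthalene-1-carboxylate
Product: 14 benzyl (1S,4aR,5S,6S,8aS)-5-[(3S)-5-(acetyloxy)-3-methylpentyl]-6-hydroxy-1,4a,6-trimethyldecahydronaphthalene-1-carboxylate
Conditions: Mn(dpm)3 (dpm = dipivaloylmethanate, 10 mol%), PhSiH3, O2 (1 atm), i-PrOH/CH2Cl2, 0 °C → rt
Reagents that add atoms: dioxygen, O=O
Why: Mukaiyama hydration (hydrogen-atom transfer to C7, O2 capture of the tertiary C8 radical, reduction of the peroxide) gives the Markovnikov tertiary alcohol, and oxygen should enter from the face opposite the axial C20 methyl so that the OH is equatorial and C17 axial.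

Step 10
Reactants: 14 benzyl (1S,4aR,5S,6S,8aS)-5-[(3S)-5-(acetyloxy)-3-methylpentyl]-6-hydroxy-1,4a,6-trimethyldecahydronaphthalene-1-carboxylate
Product: 15 (1S,4aR,5S,6S,8aS)-5-[(3S)-5-(acetyloxy)-3-methylpentyl]-6-hydroxy-1,4a,6-trimethyldecahydronaphthalene-1-carboxylic acid
Conditions: H2 (1 atm), Pd/C, EtOAc, rt
Reagents that add atoms: none
Why: Hydrogenolysis of the benzyl ester frees the hindered C18 acid without acid or base, so the primary acetate and the tertiary alcohol are kept.

**Compound list**

1 | (S)-citronellol, (3S)-3,7-dimethyloct-6-en-1-ol | OCC[C@@H](C)CCC=C(C)C | starting material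
2 | (S)-citronellyl acetate, (3S)-3,7-dimethyloct-6-en-1-yl acetate | CC(=O)OCC[C@@H](C)CCC=C(C)C | intermediate
3 | (3S,6E)-3,7-dimethyl-8-oxooct-6-en-1-yl acetate | CC(=O)OCC[C@@H](C)CC/C=C(\C)C=O | intermediate
4 | (3S,6E,8E)-3,7-dimethyl-9-(phenylsulfanyl)nona-6,8-dien-1-yl acetate | CC(=O)OCC[C@@H](C)CC/C=C(\C)/C=C/Sc1ccccc1 | intermediate
5 | 5-bromopent-1-yne | C#CCCCBr | starting material
6 | benzyl chlorooxoacetate (benzyl 2-chloro-2-oxoacetate) | O=C(Cl)C(=O)OCc1ccccc1 | starting material
7 | (E)-(5-bromo-2-methylpent-1-en-1-yl)dimethylalane | C[Al](C)/C=C(\C)CCCBr | intermediate (not isolated)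
8 | benzyl (3E)-7-bromo-4-methyl-2-oxohept-3-enoate | O=C(OCc1ccccc1)C(=O)/C=C(\C)CCCBr | intermediate
9 | benzyl 2-[(1S,2S,5R,6S)-5-[(3S)-5-(acetyloxy)-3-methylpentyl]-6-(3-bromopropyl)-4,6-dimethyl-2-(phenylsulfanyl)cyclohex-3-en-1-yl]-2-oxoacetate (keto ester, SPh, side chain and ring methyl on C6 all cis) | CC(=O)OCC[C@@H](C)CC[C@H]1[C@](C)(CCCBr)[C@@H](C(=O)C(=O)OCc2ccccc2)[C@@H](Sc3ccccc3)C=C1C | intermediate
10 | benzyl 2-[(1S,2S,5R,6S)-5-[(3S)-5-(acetyloxy)-3-methylpentyl]-6-(3-bromopropyl)-4,6-dimethyl-2-(phenylsulfanyl)cyclohex-3-en-1-yl]prop-2-enoate | CC(=O)OCC[C@@H](C)CC[C@H]1[C@](C)(CCCBr)[C@@H](C(=C)C(=O)OCc2ccccc2)[C@@H](Sc3ccccc3)C=C1C | intermediate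
11 | lithium enolate of the benzyl propanoate derived from 10 (C4 enolate bearing the C19 methyl) | CC(=O)OCC[C@@H](C)CC[C@H]1[C@](C)(CCCBr)[C@@H](C(C)=C(O[Li])OCc2ccccc2)[C@@H](Sc3ccccc3)C=C1C | intermediate (not isolated)
12 | benzyl (1S,4aS,5R,8S,8aS)-5-[(3S)-5-(acetyloxy)-3-methylpentyl]-1,4a,6-trimethyl-8-(phenylsulfanyl)-1,2,3,4,4a,5,8,8a-octahydronaphthalene-1-carboxylate (trans-fused; ester equatorial) | CC(=O)OCC[C@@H](C)CC[C@H]1[C@]2(C)CCC[C@](C)(C(=O)OCc3ccccc3)[C@H]2[C@@H](Sc4ccccc4)C=C1C | intermediate
13 | benzyl (1S,4aS,5R,8aS)-5-[(3S)-5-(acetyloxy)-3-methylpentyl]-1,4a,6-trimethyl-1,2,3,4,4a,5,8,8a-octahydronaphthalene-1-carboxylate | CC(=O)OCC[C@@H](C)CC[C@H]1[C@]2(C)CCC[C@](C)(C(=O)OCc3ccccc3)[C@H]2CC=C1C | intermediate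
14 | benzyl (1S,4aR,5S,6S,8aS)-5-[(3S)-5-(acetyloxy)-3-methylpentyl]-6-hydroxy-1,4a,6-trimethyldecahydronaphthalene-1-carboxylate | CC(=O)OCC[C@@H](C)CC[C@H]1[C@]2(C)CCC[C@](C)(C(=O)OCc3ccccc3)[C@H]2CC[C@]1(C)O | intermediate
15 | (1S,4aR,5S,6S,8aS)-5-[(3S)-5-(acetyloxy)-3-methylpentyl]-6-hydroxy-1,4a,6-trimethyldecahydronaphthalene-1-carboxylic acid | CC(=O)OCC[C@@H](C)CC[C@H]1[C@]2(C)CCC[C@](C)(C(=O)O)[C@H]2CC[C@]1(C)O | target

**Step count**

Total steps: 10. Longest linear sequence: 9 (steps 1, 2, 3, 5, 6, 7, 8, 9, 10).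

**Steps most likely to fail, with fallbacks**

Step 5. The cycloaddition may stall at the doubly substituted alkene terminus, be diverted into the oxa-[4+2] or into E/Z isomerisation of the keto ester, or be slowed by binding of the thioether to copper, giving low conversion or poor facial selectivity. The fallback uses auxiliary control under a strong achiral Lewis acid, a known combination for ester-bound dienophiles. It sets out from 5 (through 7) and 4. Alane 7 is acylated with 8-phenylmenthyl chlorooxoacetate F1, made from 8-phenylmenthol (the enantiomer that gives the ring configuration of 9, chosen by trial) and oxalyl chloride, to give 8-phenylmenthyl (3E)-7-bromo-4-methyl-2-oxohept-3-enoate F2. F2 and 4 are combined with EtAlCl2 in CH2Cl2 at −78 °C, where the aryl group of the auxiliary covers one face of the chelated keto ester, to give the 8-phenylmenthyl ester analogue of 9 F3. Transesterification with benzyl alcohol and Ti(OCH2Ph)4 in toluene comes back at 9 and returns the auxiliary.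

Step 7. The hydride may attack the acetate or the bromide, the enolate may fail to close, or closure may go through the rotamer that puts the ester axial. The fallback separates reduction from ring closure and sets out from 10. Chemoselective conjugate reduction with [(Ph3P)CuH]6 and aqueous work-up should give benzyl 2-[(1R,2S,5R,6S)-5-[(3S)-5-(acetyloxy)-3-methylpentyl]-6-(3-bromopropyl)-4,6-dimethyl-2-(phenylsulfanyl)cyclohex-3-en-1-yl]propanoate F4 as both C4 epimers, which is of no consequence. Deprotonation with KN(SiMe3)2 in THF/DMPU at −78 → 0 °C then closes ring A through the more reactive potassium enolate and comes back at 12.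

Step 8. Hydrogenolysis of the allylic C–S bond may be accompanied by migration or saturation of the C7=C8 bond or by early loss of the benzyl group. The fallback uses the sulfur to place the C8 oxygen and sets out from 12. Excess m-CPBA with NaHCO3 should give the C6 sulfone carrying a 7,8-epoxide on the face opposite the axial sulfone and C20, benzyl (1S,4aS,5S,8aS)-5-[(3S)-5-(acetyloxy)-3-methylpentyl]-7,8-epoxy-1,4a,6-trimethyl-8-(phenylsulfonyl)-decahydronaphthalene-1-carboxylate (naphthalene locants: epoxide across C6–C7, sulfone on C8) F5. Reductive elimination with SmI2 in THF/HMPA should give the allylic alcohol benzyl (1S,4aR,5S,6S,8aS)-5-[(3S)-5-(acetyloxy)-3-methylpentyl]-6-hydroxy-1,4a,6-trimethyl-1,2,3,4,4a,5,6,8a-octahydronaphthalene-1-carboxylate F6, with the tertiary OH already in place. H2 over Pd/C then saturates the ring alkene and removes the benzyl group, coming back at 15, so steps 9 and 10 are not needed.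

**Further compounds**

F1 | step 5 | 8-phenylmenthyl chlorooxoacetate (one enantiomer; configuration of the auxiliary not encoded in the SMILES of F1–F3) | CC(C)(c1ccccc1)C1CCC(C)CC1OC(=O)C(Cl)=O
F2 | step 5 | 8-phenylmenthyl (3E)-7-bromo-4-methyl-2-oxohept-3-enoate | CC(C)(c1ccccc1)C1CCC(C)CC1OC(=O)C(=O)/C=C(\C)CCCBr
F3 | step 5 | 8-phenylmenthyl ester analogue of 9 | CC(=O)OCC[C@@H](C)CC[C@H]1[C@](C)(CCCBr)[C@@H](C(=O)C(=O)OC2CC(C)CCC2C(C)(C)c3ccccc3)[C@@H](Sc4ccccc4)C=C1C
F4 | step 7 | benzyl 2-[(1R,2S,5R,6S)-5-[(3S)-5-(acetyloxy)-3-methylpentyl]-6-(3-bromopropyl)-4,6-dimethyl-2-(phenylsulfanyl)cyclohex-3-en-1-yl]propanoate (both epimers at the propanoate carbon) | CC(=O)OCC[C@@H](C)CC[C@H]1[C@](C)(CCCBr)[C@@H](C(C)C(=O)OCc2ccccc2)[C@@H](Sc3ccccc3)C=C1C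
F5 | step 8 | epoxy sulfone from 12 (sulfone on C6, epoxide across C7–C8 anti to it, labdane locants) | CC(=O)OCC[C@@H](C)CC[C@H]1[C@]2(C)CCC[C@](C)(C(=O)OCc3ccccc3)[C@H]2[C@@H](S(=O)(=O)c4ccccc4)[C@@H]5O[C@]15C
F6 | step 8 | benzyl (1S,4aR,5S,6S,8aS)-5-[(3S)-5-(acetyloxy)-3-methylpentyl]-6-hydroxy-1,4a,6-trimethyl-1,2,3,4,4a,5,6,8a-octahydronaphthalene-1-carboxylate | CC(=O)OCC[C@@H](C)CC[C@H]1[C@]2(C)CCC[C@](C)(C(=O)OCc3ccccc3)[C@H]2C=C[C@]1(C)O
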